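The ratio I watched was the split of spent X between growing chains and the loss to L.

common to all: G 4.0 mM; time 1.5 min
- spring: X 0.80 M
- summer: X 0.40 M

    X + G → Z + Q (k1 = 0.24 M⁻¹ s⁻¹)
    X + Z → Q + Z, rate k2*[Z]*[X] (k2 = 2.9 M⁻¹ s⁻¹)
    Q + Z → X + Z, rate k3*[Z] as long as [Q] is above zero (k3 = 0.33 s⁻¹)
    Q → D (k4 = 2.1 × 10⁻⁶ s⁻¹)
    X → L (k5 = 0.0081 s⁻¹)
    Z → E (k6 = 0.015 s⁻¹)

- which of the two ends with the longer chains by the average number of monomer units in a chain (chains begun, living or dead) ("neither" if they lie within 10%) (spring / summer / neither)
- average number of monomer units in a chain (chains begun, living or dead) at the end, spring
- average number of monomer units in a chain (chains begun, living or dead) at the end, summer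

- the average divides the monomer in chains by the number of chains begun, living and dead together
- run time (spring): 1.5 min

Even in summer, at the charged X, G was consumed faster than Z died, so I took the whole charge of G as Z from the start, let it decay by step 6 and froze its mean over the run, which gave X a pseudo-first-order growth constant of 0.00637 s⁻¹ beside 0.0081 s⁻¹ for the loss to L. Growth over growth plus loss is the chain share, 44.0%, and in this reckoning it follows from G and not from X. Net growth needs X above k3/k2, which is 14.2% of the charge in spring and 28.4% in summer. Integrating the now linear equation for X put Q at 25.5% of the charge in spring and 18.9% in summer. Dividing by the charge of G, taken as the chains begun, gave lengths of 50.9 and 18.9, with spring longer.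

The forecast, “Treat this as living polymerisation with a ceiling”, said spring, with 53 and 19, its spring length standing above mine.

The simulation gave 53.0 in spring and 19.0 in summer, so spring ended longer, as the forecast said.

Summer ended shorter because of its smaller charge of X: given spring's X, it reached 53.0 against 19.0. For the neighbour of spring with 0.010 M of G, the odds of the share grow with G in my reckoning, so I put the share at 66.3%, which put Q at 46.2% of the charge and the length at 37.0. The simulation gave that neighbour Q at 48.0% and a length of 38.4, shorter than in spring.

The rate constants were drawn at random within sensible limits; the result is computed.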